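Decide first what stopped these flasks. The theta plateau, read as 0.0333 M, is less than the partner charged, and the delta plateau, read as 0.123 M, is less than the left-handed substrate charged, so these readings speak against a reagent running out, but they do not tell a reversible step from a dying catalyst. I choose the dying catalyst as my working assumption, and what follows is reckoned on it.

in all of them: left-handed substrate 0.25 M; right-handed substrate 0.25 M; free catalyst 25 mM

| charge | partner | remark |
|---|---|---|
| theta | 0.19 M | run made earlier |
| delta | 0.75 M | run made earlier |
| flask | 0.375 M |  |

| run | time / min | left-handed product / % |
|---|---|---|
| theta | 0.333 | 3.7 |
| theta | 0.833 | 9.2 |
| theta | 1.50 | 7.0 |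
| theta | 2.50 | 6.6 |
| theta | 4.00 | 6.4 |
| delta | 0.250 | 14.4 |
| delta | 0.500 | 19.3 |
| delta | 1.00 | 22.1 |
| delta | 2.00 | 25.3 |
| delta | 4.00 | 23.9 |

(each reading ± 1 percentage point)

1. apparent order in partner when 10% of the left-handed substrate and right-handed substrate together are converted (percent change of the rate of making left-handed product for one percent more partner charged)
2. factor on the rate of making left-handed product when 10% of the left-handed substrate and right-handed substrate together are converted if partner is charged twice over

- free catalyst is single-handed; left-handed substrate and right-handed substrate are mirror images of each other, charged as a racemate, each of them at the stated concentration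
- the numbers in the tables scatter with a standard deviation of 1 percentage point

Follow one catalyst molecule: at each moment, on my reading, it either turns over, with a chance proportional to partner times left-handed substrate, or dies. Integrating that third-order rate up to each plateau, with one partner and one left-handed substrate used per product, gives 0.830 M⁻¹ for theta and 0.996 M⁻¹ for delta, so you carry their mean 0.913 M⁻¹, the lifetime dose, the integral over time of rate constant times free catalyst.

In the flask, reaching 10% means 0.0500 M of left-handed product and spends 0.640 M⁻¹, which leaves 29.9% of the dose, my estimate of the share of catalyst still free. The rate there goes as partner left times left-handed substrate left times dose unspent, so more partner acts directly and also arrives at that level with more catalyst alive. My reckoning gives an order of 3.67 and, for doubled partner, a factor of 4.78.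

The forecast says 3.5 and 4.5, reading the runs as “a fast, reversible catalysed step”.

The flask gives 3.5 and 4.60.

    partner + free catalyst + right-handed substrate → free catalyst + right-handed product (k = 0.0109 M⁻² s⁻¹)
    free catalyst → spent catalyst (k = 0.0478 s⁻¹)
    partner + free catalyst + left-handed substrate → free catalyst + left-handed product (k = 1.77 M⁻² s⁻¹)

Turnover ran while free catalyst lasted: at 0.300 min the flask held 8.58% left-handed product and 42.3% free catalyst, while the carried dose, applied to that product, leaves 41.5% unspent. By 1.50 min, with free catalyst down to 1.35%, 99% of the left-handed turnover up to 3.00 min was done, and at 30.0 min left-handed product stood at 13.4% with 81.9% of the partner still there.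

The earlier runs and the new flask stem from a simulated flask with constants of no real substance; noise was put on by code.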